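**Retrosynthetic overview**
- Target ⇒ acetylation, SeO2 oxidation at C30 and oxidation at C3 of a farnesyl-extended diol; C11–C12 comes from a copper-catalysed sp3–sp3 coupling of a C11 organomagnesium with (2E,6E)-farnesyl bromide.
- C8 tertiary alcohol ⇒ Mukaiyama hydration of a Δ7 alkene; ring A (formed second and last) ⇒ hydrogen-atom-transfer radical cyclization of the C5 isopropenyl group onto a C3 aldehyde, which gives the cis ring fusion.
- Key bond C9–C11 ⇒ [2,3]-sigmatropic Wittig–Still rearrangement of a 7β-allylic stannylmethyl ether (chirality transfer C7 → C9).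
- 7β-Allylic alcohol ⇒ Wharton transposition of the epoxy ketone of a 6,6-dialkylated carvone; ring B is bought as (S)-carvone, whose C5 stereocentre controls C10, C7, then C9 and C8.

Assumption: the SMILES is read literally, i.e. (5S,8R,9R,10S) with H-5 on the face of the C-10 methyl (cis-fused decalin, 5β-H); polypodane numbering (C1–C10 ring carbons, C11–C22 chain, C30 = CH2OAc) and α/β (β = face of the C-10 methyl) are used for all intermediates.

**Route**

Step 1
Reactants: 1 (S)-(+)-carvone; 2 2-(2-bromoethyl)-1,3-dioxolane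
Product: 4 (5S,6R)-6-[2-(1,3-dioxolan-2-yl)ethyl]-2-methyl-5-(prop-1-en-2-yl)cyclohex-2-en-1-one (major 5,6-trans epimer), via lithium dienolate 3 (not isolated)
Conditions: LiN(iPr)2, THF, −78 °C; then 2, HMPA, Bu4NI (cat.), −78 → 0 °C
Reagents that add atoms: 2-(2-bromoethyl)-1,3-dioxolane (2), BrCCC1OCCO1
Why: Kinetic deprotonation of the cross-conjugated enone occurs only at the α′-CH2 (C10) and the lithium dienolate is alkylated by the primary halide (SN2 enolate alkylation); the new C10 centre forms mainly trans to the isopropenyl group but is erased again in step 2.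

Step 2
Reactants: 4
Product: 6 (5R,6S)-6-[2-(1,3-dioxolan-2-yl)ethyl]-2,6-dimethyl-5-(prop-1-en-2-yl)cyclohex-2-en-1-one (10β-methyl; acetal chain cis to isopropenyl), via lithium enolate 5 (not isolated)
Conditions: LiN(iPr)2, THF, −78 → −20 °C; MeI, −78 → 0 °C
Reagents that add atoms: iodomethane, CI
Why: Enolate alkylation of a 6-substituted carvone: MeI attacks the enolate face anti to the adjacent C5 isopropenyl group, so the methyl ends β (trans to isopropenyl) and the acetal chain α (cis to it), which fixes the quaternary C10 stereocentre under control of C5.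

Step 3
Reactants: 6
Product: 7 7β,8β-epoxy ketone of 6 [3-[2-(1,3-dioxolan-2-yl)ethyl]-1,3-dimethyl-4-(prop-1-en-2-yl)-7-oxabicyclo[4.1.0]heptan-2-one; epoxide trans to isopropenyl]
Conditions: 30% H2O2, NaOH (cat.), MeOH, 0 °C
Reagents that add atoms: hydrogen peroxide, OO
Why: Weitz–Scheffer nucleophilic epoxidation: hydroperoxide adds axially to C7 anti to the C5 isopropenyl group, as it does with carvone itself, giving the 7β,8β-epoxide while the isolated isopropenyl alkene and the acetal are inert.

Step 4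
Reactants: 7
Product: 9 7β-hydroxy-Δ8(9) allylic alcohol [4-[2-(1,3-dioxolan-2-yl)ethyl]-2,4-dimethyl-5-(prop-1-en-2-yl)cyclohex-2-en-1-ol; OH trans to isopropenyl], via epoxy hydrazone 8 (not isolated)
Conditions: N2H4·H2O (5 equiv), AcOH (cat.), MeOH, rt → 50 °C
Reagents that add atoms: none
Why: Wharton transposition: the hydrazone opens the epoxide to an alkenyl diazene that loses N2, moving the alkene to C8=C9 and leaving the C7–O bond untouched, so the alcohol is 7β.

Step 5
Reactants: 9
Product: 11 tributylstannylmethyl ether of 9, via potassium alkoxide 10 (not isolated)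
Conditions: KH, THF, 0 °C; Bu3SnCH2I, rt
Reagents that add atoms: (iodomethyl)tributylstannane, CCCC[Sn](CCCC)(CCCC)CI
Why: Williamson etherification of the secondary allylic alkoxide with the reactive α-stannyl iodide; no stereocentre is touched.

Step 6
Reactants: 11
Product: 13 {6-[2-(1,3-dioxolan-2-yl)ethyl]-2,6-dimethyl-5-(prop-1-en-2-yl)cyclohex-2-en-1-yl}methanol (9β-CH2OH; Δ7), via lithiomethyl ether 12 (not isolated)
Conditions: nBuLi, THF, −78 → −20 °C; then H2O
Reagents that add atoms: none
Why: Wittig–Still [2,3]-sigmatropic rearrangement: tin–lithium exchange gives the α-oxy carbanion, which bonds to C9 suprafacially on the face of the C7 oxygen (β), so chirality passes from C7 to C9 (9β-CH2OH, 9α-H) and the alkene moves to C7=C8.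

Step 7
Reactants: 13
Product: 14 3-[2-(hydroxymethyl)-1,3-dimethyl-6-(prop-1-en-2-yl)cyclohex-3-en-1-yl]propanal
Conditions: aq. HCl (1 M), THF, rt
Reagents that add atoms: water, O
Why: Mild acid-catalysed acetal hydrolysis frees the aldehyde without touching the alkenes or the primary alcohol.

Step 8
Reactants: 14
Product: 15 5β-drim-7-ene-3,11-diol (cis-fused decalin; C3 epimers)
Conditions: Fe(acac)3 (30 mol %), PhSiH3, EtOH, 60 °C, 0.02 M
Reagents that add atoms: none
Why: Metal-hydride hydrogen-atom-transfer (Mukaiyama-type) radical cyclization: the iron hydride delivers H to the CH2 of the 1,1-disubstituted isopropenyl group faster than to the trisubstituted ring alkene, and the tertiary C4 centre adds 6-exo to the aldehyde, forming C3–C4, the gem-dimethyl carbon and ring A, cis-fused because the two tethers on C5 and C10 are cis (the C3 alcohol is an epimer mixture that is oxidised in step 12).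

Step 9
Reactants: 15
Product: 17 5β-drimane-3,8α,11-triol, via tertiary hydroperoxide 16 (not isolated)
Conditions: Mn(dpm)3 (10 mol %), PhSiH3, O2 (1 atm), iPrOH/CH2Cl2, 0 °C → rt; then P(OEt)3
Reagents that add atoms: dioxygen, O=O
Why: Mukaiyama (Markovnikov) hydration: hydrogen-atom transfer to C7 leaves the tertiary C8 centre, which takes up O2 from the α face, anti to the C10 methyl and the C9 hydroxymethyl group, so the alcohol is 8α and the methyl 8β, as is usual for labd-7-enes.

Step 10
Reactants: 17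
Product: 18 11-iodo-5β-drimane-3,8α-diol
Conditions: I2, PPh3, imidazole, toluene/MeCN, rt
Reagents that add atoms: iodine, II
Why: Garegg–Samuelsson (Appel-type) iodination is selective for the only primary alcohol; the neopentyl-like secondary C3–OH and the tertiary C8–OH do not react under these conditions.

Step 11
Reactants: 18; 19 (2E,6E)-farnesyl bromide
Product: 22 5β-polypoda-13E,17E,21-triene-3,8α-diol, via trilithium dialkoxide 20 (not isolated), via alkylmagnesium bromide 21 (not isolated)
Conditions: tBuLi (4.2 equiv), Et2O, −78 °C; MgBr2·OEt2; then 19, Li2CuCl4 (5 mol %), THF, −78 → 0 °C; H2O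
Reagents that add atoms: (2E,6E)-farnesyl bromide (19), BrC/C=C(C)/CC/C=C(C)/CCC=C(C)C
Why: Lithium–iodine exchange (the first two equivalents of tBuLi deprotonate the alcohols), transmetalation to magnesium and Kochi–Schlosser Li2CuCl4-catalysed coupling: the alkyl group attacks the unhindered primary carbon of the γ,γ-disubstituted allylic bromide (SN2, not SN2′) with retention of both E alkenes, forming C11–C12.

Step 12
Reactants: 22
Product: 23 8α-hydroxy-5β-polypoda-13E,17E,21-trien-3-one
Conditions: Dess–Martin periodinane, CH2Cl2, rt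
Reagents that add atoms: none
Why: Dess–Martin oxidation converts the only oxidisable (secondary) alcohol into the C3 ketone, merging the C3 epimers; the tertiary C8–OH and the alkenes are inert.

Step 13
Reactants: 23
Product: 24 8α,30-dihydroxy-5β-polypoda-13E,17E,21E-trien-3-one
Conditions: SeO2 (0.3 equiv), tBuOOH, salicylic acid (cat.), CH2Cl2, 0 °C → rt (stopped at partial conversion, 23 recycled)
Reagents that add atoms: tert-butyl hydroperoxide, CC(C)(C)OO (oxygen relayed by SeO2, O=[Se]=O)
Why: Sharpless catalytic SeO2 allylic oxidation: ene reaction at the most electron-rich and least hindered terminal alkene followed by a [2,3]-sigmatropic shift oxidises only the E-methyl group (C30), giving the (21E)-allylic alcohol.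

Step 14
Reactants: 24
Product: 25 (5S,8R,9R,10S)-30-acetoxy-8-hydroxypolypoda-13E,17E,21E-trien-3-one
Conditions: Ac2O, pyridine, CH2Cl2, 0 °C
Reagents that add atoms: acetic anhydride, CC(=O)OC(C)=O
Why: Acylation (nucleophilic acyl substitution) of the primary allylic alcohol; the tertiary C8–OH is not acetylated under these conditions, which gives the target.

**Compound list**

1 | (S)-(+)-carvone | CC1=CC[C@@H](CC1=O)C(C)=C | starting material
2 | 2-(2-bromoethyl)-1,3-dioxolane | BrCCC1OCCO1 | starting material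
3 | lithium dienolate of 1 (O–Li on C9, C9=C10) | [Li]OC1=C[C@@H](C(C)=C)CC=C1C | intermediate
4 | (5S,6R)-6-[2-(1,3-dioxolan-2-yl)ethyl]-2-methyl-5-(prop-1-en-2-yl)cyclohex-2-en-1-one (major trans epimer) | O=C1[C@H](CCC2OCCO2)[C@@H](C(C)=C)CC=C1C | intermediate
5 | lithium enolate of 4 | [Li]OC1=C(CCC2OCCO2)[C@@H](C(C)=C)CC=C1C | intermediate
6 | (5R,6S)-6-[2-(1,3-dioxolan-2-yl)ethyl]-2,6-dimethyl-5-(prop-1-en-2-yl)cyclohex-2-en-1-one (methyl trans, acetal chain cis to isopropenyl) | O=C1[C@@](C)(CCC2OCCO2)[C@@H](C(C)=C)CC=C1C | intermediate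
7 | 7β,8β-epoxy ketone of 6 (epoxide trans to isopropenyl, cis to the C10 methyl) | O=C1[C@@](C)(CCC3OCCO3)[C@@H](C(C)=C)C[C@@H]2O[C@]12C | intermediate
8 | hydrazone of 7 | NN=C1[C@@](C)(CCC3OCCO3)[C@@H](C(C)=C)C[C@@H]2O[C@]12C | intermediate
9 | 4-[2-(1,3-dioxolan-2-yl)ethyl]-2,4-dimethyl-5-(prop-1-en-2-yl)cyclohex-2-en-1-ol (7β-OH, cis to the C10 methyl, trans to isopropenyl) | CC1=C[C@@](C)(CCC2OCCO2)[C@@H](C(C)=C)C[C@@H]1O | intermediate
10 | potassium alkoxide of 9 | CC1=C[C@@](C)(CCC2OCCO2)[C@@H](C(C)=C)C[C@@H]1O[K] | intermediate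
11 | tributylstannylmethyl ether of 9 | CC1=C[C@@](C)(CCC2OCCO2)[C@@H](C(C)=C)C[C@@H]1OC[Sn](CCCC)(CCCC)CCCC | intermediate
12 | lithiomethyl ether of 9 | CC1=C[C@@](C)(CCC2OCCO2)[C@@H](C(C)=C)C[C@@H]1OC[Li] | intermediate
13 | {6-[2-(1,3-dioxolan-2-yl)ethyl]-2,6-dimethyl-5-(prop-1-en-2-yl)cyclohex-2-en-1-yl}methanol (9β-CH2OH cis to the C10 methyl, trans to isopropenyl) | OC[C@H]1C(C)=CC[C@H](C(C)=C)[C@]1(C)CCC2OCCO2 | intermediate
14 | 3-[2-(hydroxymethyl)-1,3-dimethyl-6-(prop-1-en-2-yl)cyclohex-3-en-1-yl]propanal (configuration as 13) | OC[C@H]1C(C)=CC[C@H](C(C)=C)[C@]1(C)CCC=O | intermediate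
15 | 5β-drim-7-ene-3,11-diol (cis-fused, 9β-CH2OH, 10β-CH3, C3 epimers) | OC[C@@H]1[C@@]2(C)CCC(O)C(C)(C)[C@H]2CC=C1C | intermediate
16 | 8α-hydroperoxy-5β-drimane-3,11-diol | OC[C@@H]1[C@@]2(C)CCC(O)C(C)(C)[C@H]2CC[C@@]1(C)OO | intermediate
17 | 5β-drimane-3,8α,11-triol | OC[C@@H]1[C@@]2(C)CCC(O)C(C)(C)[C@H]2CC[C@@]1(C)O | intermediate
18 | 11-iodo-5β-drimane-3,8α-diol | IC[C@@H]1[C@@]2(C)CCC(O)C(C)(C)[C@H]2CC[C@@]1(C)O | intermediate
19 | (2E,6E)-farnesyl bromide | BrC/C=C(C)/CC/C=C(C)/CCC=C(C)C | starting material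
20 | trilithium derivative of 18 (C11–Li, two O–Li) | [Li]C[C@@H]1[C@@]2(C)CCC(O[Li])C(C)(C)[C@H]2CC[C@@]1(C)O[Li] | intermediate
21 | C11 alkylmagnesium bromide (dilithium dialkoxide) | Br[Mg]C[C@@H]1[C@@]2(C)CCC(O[Li])C(C)(C)[C@H]2CC[C@@]1(C)O[Li] | intermediate
22 | 5β-polypoda-13E,17E,21-triene-3,8α-diol (C3 epimers) | CC(C)=CCC/C(C)=C/CC/C(C)=C/CC[C@@H]1[C@@]2(C)CCC(O)C(C)(C)[C@H]2CC[C@@]1(C)O | intermediate
23 | 8α-hydroxy-5β-polypoda-13E,17E,21-trien-3-one | CC(C)=CCC/C(C)=C/CC/C(C)=C/CC[C@@H]1[C@@]2(C)CCC(=O)C(C)(C)[C@H]2CC[C@@]1(C)O | intermediate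
24 | 8α,30-dihydroxy-5β-polypoda-13E,17E,21E-trien-3-one | OC/C(C)=C/CC/C(C)=C/CC/C(C)=C/CC[C@@H]1[C@@]2(C)CCC(=O)C(C)(C)[C@H]2CC[C@@]1(C)O | intermediate
25 | (5S,8R,9R,10S)-30-acetoxy-8-hydroxypolypoda-13E,17E,21E-trien-3-one | CC(=O)OC/C(C)=C/CC/C(C)=C/CC/C(C)=C/CC[C@@H]1[C@@]2(C)CCC(=O)C(C)(C)[C@H]2CC[C@@]1(C)O | target

**Step count**
Total: 14 steps. Longest linear sequence: 14 steps, from 1.

**Steps most likely to fail, with fallbacks**

Step 4 (Wharton transposition). The carbonyl is flanked by the quaternary C10 and the fully substituted epoxide carbon, so hydrazone formation may be too slow. The fallback sets out from 7: NaBH4 in MeOH reduces the ketone to the epoxy alcohol F1 (either C9 epimer). Cp2TiCl, made from Cp2TiCl2 and Zn dust in THF, then opens the epoxide homolytically at C8; capture of the tertiary centre by a second equivalent of this trivalent titanium reagent and β-elimination of the C9 oxygen give the same allylic alcohol. The route is rejoined at 9.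

Step 8 (radical closure of ring A). Addition of the tertiary centre to an aldehyde is reversible, and hydrogen-atom transfer to the ring alkene can compete. The fallback sets out from 14: I2 in aqueous NH3/THF converts the aldehyde into the nitrile F2. The same Fe(acac)3/PhSiH3 conditions then close ring A onto the nitrile, where the addition is not reversed, and acidic work-up hydrolyses the imine to the hydroxy ketone F3. NaBH4 reduction of the C3 ketone returns the diol, and the route is rejoined at 15.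

Step 11 (organometallic coupling). The β-branched alkyllithium carries two alkoxides and may aggregate or give SN2′ product. The fallback sets out from 18: PhSO2Na in DMF at 80 °C gives the phenyl sulfone F4. Deprotonation with nBuLi (3 equiv, THF/HMPA, −78 °C) and C-alkylation with 19 give the farnesylated sulfone F5 (C11 epimers). Reductive desulfonylation with Na(Hg)/Na2HPO4 in MeOH then gives the coupled diol, and the route is rejoined at 22.

**Further compounds**

F1 | step 4 | 3-[2-(1,3-dioxolan-2-yl)ethyl]-1,3-dimethyl-4-(prop-1-en-2-yl)-7-oxabicyclo[4.1.0]heptan-2-ol (epoxy alcohol from 7, C9 epimers) | OC1[C@@](C)(CCC3OCCO3)[C@@H](C(C)=C)C[C@@H]2O[C@]12C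
F2 | step 8 | 3-[2-(hydroxymethyl)-1,3-dimethyl-6-(prop-1-en-2-yl)cyclohex-3-en-1-yl]propanenitrile | OC[C@H]1C(C)=CC[C@H](C(C)=C)[C@]1(C)CCC#N
F3 | step 8 | 11-hydroxy-5β-drim-7-en-3-one | OC[C@@H]1[C@@]2(C)CCC(=O)C(C)(C)[C@H]2CC=C1C
F4 | step 11 | 11-(phenylsulfonyl)-5β-drimane-3,8α-diol | O=S(=O)(C[C@@H]1[C@@]2(C)CCC(O)C(C)(C)[C@H]2CC[C@@]1(C)O)c1ccccc1
F5 | step 11 | 11-(phenylsulfonyl)-5β-polypoda-13E,17E,21-triene-3,8α-diol (C11 epimers) | CC(C)=CCC/C(C)=C/CC/C(C)=C/CC(S(=O)(=O)c1ccccc1)[C@@H]1[C@@]2(C)CCC(O)C(C)(C)[C@H]2CC[C@@]1(C)O
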